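**Plan**

1. Cuts: (i) the side chain at C5–CH= (Heck reaction, with ester to CH2OH last); (ii) O1–C2 of the dihydrofuran ring; (iii) C2–C3. Cut (iii) is made inside the molecule. C2 starts as the carbonyl carbon of a veratroyl ester on O1 and is moved from O1 to C3.
2. Enabling feature: C3 is a benzylic CH(CH3) on ring A, ortho to O1, which is the retron of a Markovnikov Cu–H addition to a 2-vinylphenol. C2 is bonded to both O1 and C3, so an acyl group on O1 lies one five-membered transition state away from C3. C2 also carries the 3,4-dimethoxyphenyl ring, whose para-methoxy group makes the C2–O bond ionisable.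
3. Forward: both benzene rings are bought. Wittig reaction and O-acylation give the flat, achiral ester 4, and the CuH cascade turns it into open-chain 7. The only new ring (O1–C2–C3–C3a–C7a) closes in step 4, and the C3 chain is joined at C5 afterwards.
4. Stereochemistry: C3 (S) comes from the chiral ligand in the hydrocupration. C2 (S) comes from C3, because both carbinol epimers close through one planar cation, anti to the methyl group (trans). The E-alkene comes from the Heck reaction.

Key step: step 3

Assumption: the acyl transfer is taken to go with retention at carbon; the Ph-BPE enantiomer that gives the drawn C3 configuration from ester 4 is chosen by trial.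

**Route**

Step 1
Reactants: 1 5-bromo-2-hydroxy-3-methoxybenzaldehyde
Product: 2 4-bromo-2-methoxy-6-vinylphenol
Conditions: MePPh3Br (1.5 equiv), KOt-Bu (2.6 equiv), THF, 0 °C → rt; then 1 M HCl, 0 °C
Reagents that add atoms: methyltriphenylphosphonium bromide, C[P+](c1ccccc1)(c1ccccc1)c1ccccc1.[Br-]
Why: Wittig methylenation of a salicylaldehyde, in which the extra base stores the phenol as its phenoxide and the aldehyde still reacts with the unstabilised ylide; no stereocentre is formed.

Step 2
Reactants: 2 4-bromo-2-methoxy-6-vinylphenol; 3 3,4-dimethoxybenzoyl chloride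
Product: 4 4-bromo-2-methoxy-6-vinylphenyl 3,4-dimethoxybenzoate
Conditions: Et3N, DMAP (cat.), CH2Cl2, 0 °C → rt
Reagents that add atoms: none
Why: DMAP-catalysed O-acylation (Schotten–Baumann type esterification) of a phenol with an aroyl chloride, which places the future C2 on O1 and needs no protecting group.

Step 3
Reactants: 4 4-bromo-2-methoxy-6-vinylphenyl 3,4-dimethoxybenzoate
Product: 7 4-bromo-2-[(2S)-1-(3,4-dimethoxyphenyl)-1-hydroxypropan-2-yl]-6-methoxyphenol (both C1 epimers), via silylated ketone 5 (not isolated), via bis-silyl ether 6 (not isolated)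
Conditions: Cu(OAc)2 (5 mol %), Ph-BPE (6 mol %, enantiomer chosen for the configuration of 7), Me(MeO)2SiH (4 equiv), THF, rt → 40 °C; then MeOH, NH4F (cat.), rt
Reagents that add atoms: none
Why: Proposed new method: L*Cu–H adds to the vinyl group in the Markovnikov sense to give an (S)-1-arylethylcopper centre at C3, and this C–Cu bond attacks, with retention, the ester carbonyl held on the ortho oxygen O1, so that the veratroyl group migrates 1,4 from O1 to C3; the copper phenoxide set free is turned over by the silane to silyl ether 5 and L*Cu–H, and a second, slower Cu–H cycle reduces the aryl ketone to 6 before it can enolise. The closest known reaction types are the CuH-catalysed enantioselective reductive coupling of vinylarenes with aromatic carboxylic anhydrides (hydroacylation followed by in situ ketone reduction), the CuH-catalysed cyclisation of N-(2-vinylaryl) aldimines to 2-aryl-3-methylindolines (the nitrogen counterpart of this ring) and the anionic homologous Fries shift of laterally metalated aryl carbamates; the only new element is an aryl ester as internal acyl donor. The C2–C3 bond forms by 5-exo-trig attack through a cyclic 2-oxido-2,3-dihydrobenzofuran tetrahedral intermediate that collapses again, so no ring persists in 7 and the lasting closure is left to step 4. C3 is set by the ligand in the enantiofacial hydrocupration, while the carbinol centre is left uncontrolled on purpose because step 4 erases it. The step needs Cu–H to choose the styrene over the aryl ester and the C–Br bond: vinylarenes are the fastest substrates of phosphine–CuH, the ester is shielded from intermolecular attack by its two ortho substituents and its electron-rich acyl group yet lies within bonding distance of C3, and aryl bromides are inert to CuH.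

Step 4
Reactants: 7 4-bromo-2-[(2S)-1-(3,4-dimethoxyphenyl)-1-hydroxypropan-2-yl]-6-methoxyphenol (both C1 epimers)
Product: 8 (2S,3S)-5-bromo-2-(3,4-dimethoxyphenyl)-7-methoxy-3-methyl-2,3-dihydrobenzofuran
Conditions: camphorsulfonic acid (10 mol %), 4 Å MS, CH2Cl2 (0.02 M), 0 °C
Reagents that add atoms: none
Why: Acid-catalysed SN1 cyclodehydration in which both carbinol epimers ionise to the same para-methoxy-stabilised benzylic cation, and the phenol captures it (5-exo-trig) through the conformer with C3–H eclipsing the aryl group (least A1,3 strain), so O1 adds anti to the C3 methyl group and C2 becomes S (trans).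

Step 5
Reactants: 8 (2S,3S)-5-bromo-2-(3,4-dimethoxyphenyl)-7-methoxy-3-methyl-2,3-dihydrobenzofuran; 9 methyl acrylate
Product: 10 methyl (E)-3-[(2S,3S)-2-(3,4-dimethoxyphenyl)-7-methoxy-3-methyl-2,3-dihydrobenzofuran-5-yl]acrylate
Conditions: Pd(OAc)2 (5 mol %), P(o-tol)3 (12 mol %), K2CO3, DMF, 100 °C
Reagents that add atoms: none
Why: Mizoroki–Heck reaction, in which syn insertion and syn β-hydride elimination should give the E-enoate, and C2 and C3 carry no acidic hydrogen and are not touched by the base.

Step 6
Reactants: 10 methyl (E)-3-[(2S,3S)-2-(3,4-dimethoxyphenyl)-7-methoxy-3-methyl-2,3-dihydrobenzofuran-5-yl]acrylate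
Product: 11 (E)-3-[(2S,3S)-2-(3,4-dimethoxyphenyl)-7-methoxy-3-methyl-2,3-dihydrobenzofuran-5-yl]prop-2-en-1-ol (target)
Conditions: DIBAL-H (2.5 equiv), CH2Cl2, −78 °C; aq. Rochelle salt
Reagents that add atoms: none
Why: 1,2-reduction of an α,β-unsaturated ester with DIBAL-H to the allylic alcohol, with a neutral work-up that spares the acid-sensitive cinnamyl alcohol, the alkene geometry and the benzylic ether.

**Compound list**

1 | 5-bromo-2-hydroxy-3-methoxybenzaldehyde | COc1cc(Br)cc(C=O)c1O | starting material
2 | 4-bromo-2-methoxy-6-vinylphenol | COc1cc(Br)cc(C=C)c1O | intermediate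
3 | 3,4-dimethoxybenzoyl chloride | COc1ccc(C(=O)Cl)cc1OC | starting material
4 | 4-bromo-2-methoxy-6-vinylphenyl 3,4-dimethoxybenzoate | COc1ccc(C(=O)Oc2c(OC)cc(Br)cc2C=C)cc1OC | intermediate
5 | (2S)-2-[5-bromo-2-{[dimethoxy(methyl)silyl]oxy}-3-methoxyphenyl]-1-(3,4-dimethoxyphenyl)propan-1-one (not isolated) | COc1ccc(C(=O)[C@@H](C)c2cc(Br)cc(OC)c2O[Si](C)(OC)OC)cc1OC | intermediate
6 | bis[dimethoxy(methyl)silyl] ether of 7, both C1 epimers (not isolated) | COc1ccc(C(O[Si](C)(OC)OC)[C@@H](C)c2cc(Br)cc(OC)c2O[Si](C)(OC)OC)cc1OC | intermediate
7 | 4-bromo-2-[(2S)-1-(3,4-dimethoxyphenyl)-1-hydroxypropan-2-yl]-6-methoxyphenol, both C1 epimers | COc1ccc(C(O)[C@@H](C)c2cc(Br)cc(OC)c2O)cc1OC | intermediate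
8 | (2S,3S)-5-bromo-2-(3,4-dimethoxyphenyl)-7-methoxy-3-methyl-2,3-dihydrobenzofuran | COc1ccc([C@H]2Oc3c(OC)cc(Br)cc3[C@@H]2C)cc1OC | intermediate
9 | methyl acrylate | C=CC(=O)OC | starting material
10 | methyl (E)-3-[(2S,3S)-2-(3,4-dimethoxyphenyl)-7-methoxy-3-methyl-2,3-dihydrobenzofuran-5-yl]acrylate | COc1ccc([C@H]2Oc3c(OC)cc(/C=C/C(=O)OC)cc3[C@@H]2C)cc1OC | intermediate
11 | (E)-3-[(2S,3S)-2-(3,4-dimethoxyphenyl)-7-methoxy-3-methyl-2,3-dihydrobenzofuran-5-yl]prop-2-en-1-ol | COc1ccc([C@H]2Oc3c(OC)cc(/C=C/CO)cc3[C@@H]2C)cc1OC | target

Total step count: 6. Longest linear sequence: 6 (1 → 2 → 4 → 7 → 8 → 10 → 11).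

**Steps most likely to fail**

Risk 1, step 3 (Proposed new method):
- The acyl shift may be too slow on an electron-rich ester flanked by two ortho groups. Silylation or protonation of the C–Cu bond, or Cu–H cleavage of the ester, could then take over.
- Enolisation of the ketone by the copper phenoxide before the second reduction would erode the configuration at C3.
- Incomplete ketone reduction alone is harmless. A borohydride reduction during the methanolic work-up would complete it, since the carbinol configuration does not matter.
- The fallback uses known chemistry and sets out from 2. The phenol is silylated (TBSCl, imidazole, DMF) to tert-butyl(4-bromo-2-methoxy-6-vinylphenoxy)dimethylsilane F1. Acid chloride 3 and 3,4-dimethoxybenzoic acid (Et3N, CH2Cl2) give 3,4-dimethoxybenzoic anhydride F2.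
- The intermolecular CuH-catalysed enantioselective reductive coupling of vinylarene F1 with anhydride F2 uses Cu(OAc)2, (S,S)-Ph-BPE and Me(MeO)2SiH, with in situ ketone reduction and methanolysis. It should give (2S)-2-[5-bromo-2-(tert-butyldimethylsilyloxy)-3-methoxyphenyl]-1-(3,4-dimethoxyphenyl)propan-1-ol F3; if the sense of this anhydride coupling proves opposite, (R,R)-Ph-BPE is used. TBAF in THF then frees the phenol, and the route is rejoined at 7.

Risk 2, step 4:
- Loss of the C3 proton from the benzylic cation, in competition with ring closure, followed by re-protonation, would racemise C3.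
- Intermolecular Friedel–Crafts alkylation of the electron-rich rings would consume material.
- The fallback sets out from 7 and replaces ionisation by a stereospecific displacement under neutral conditions. In a Mitsunobu cyclodehydration (PPh3, DIAD, THF, 0 °C) the carbinol is activated as its oxyphosphonium salt and displaced by the phenoxide with inversion.
- The (1R) epimer gives 8 directly, where the route is rejoined. The (1S) epimer gives (2R,3S)-5-bromo-2-(3,4-dimethoxyphenyl)-7-methoxy-3-methyl-2,3-dihydrobenzofuran F4, which is removed by chromatography.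

Risk 3, step 5:
- Oxidative addition of palladium(0) into the electron-rich C5–Br bond (para to O1) may be slow, and the catalyst may decay at the temperature needed.
- The fallback sets out from 8 and builds the enoate by carbonyl olefination instead of cross-coupling. Bromine–lithium exchange (n-BuLi, THF, −78 °C) and a DMF quench give (2S,3S)-2-(3,4-dimethoxyphenyl)-7-methoxy-3-methyl-2,3-dihydrobenzofuran-5-carbaldehyde F5.
- A Horner–Wadsworth–Emmons reaction with trimethyl phosphonoacetate (NaH, THF, 0 °C) should give the E-enoate, and the route is rejoined at 10.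

**Further compounds**

F1 | step 3 | tert-butyl(4-bromo-2-methoxy-6-vinylphenoxy)dimethylsilane | COc1cc(Br)cc(C=C)c1O[Si](C)(C)C(C)(C)C
F2 | step 3 | 3,4-dimethoxybenzoic anhydride | COc1ccc(C(=O)OC(=O)c2ccc(OC)c(OC)c2)cc1OC
F3 | step 3 | (2S)-2-[5-bromo-2-(tert-butyldimethylsilyloxy)-3-methoxyphenyl]-1-(3,4-dimethoxyphenyl)propan-1-ol, both C1 epimers | COc1ccc(C(O)[C@@H](C)c2cc(Br)cc(OC)c2O[Si](C)(C)C(C)(C)C)cc1OC
F4 | step 4 | (2R,3S)-5-bromo-2-(3,4-dimethoxyphenyl)-7-methoxy-3-methyl-2,3-dihydrobenzofuran | COc1ccc([C@@H]2Oc3c(OC)cc(Br)cc3[C@@H]2C)cc1OC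
F5 | step 5 | (2S,3S)-2-(3,4-dimethoxyphenyl)-7-methoxy-3-methyl-2,3-dihydrobenzofuran-5-carbaldehyde | COc1ccc([C@H]2Oc3c(OC)cc(C=O)cc3[C@@H]2C)cc1OC
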